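The numbers of this flask were chosen freely; what happens was integrated by code.

In theta a small charge of nucleophile stood at less than the electrophile, and each coupling set free one acid that could bind a further nucleophile.

| flask | electrophile | nucleophile | gas | time |
|---|---|---|---|---|
| theta | 0.063 M | 0.0500 M | 28 mM (held) | 20 s |
| delta | 0.063 M | 0.0660 M | 28 mM (held) | 20 s |

    electrophile + nucleophile → acid set free + target (k1 = 57.6 /M/s)
    nucleophile + acid set free ⇌ protonated nucleophile, settled at all times (K2 = 690 /M)
    acid set free + free base ⇌ salt of the base, settled at all times (K3 = 3.27 × 10⁶ /M)
    crystals ⇌ acid set free, rate k4*(cs4 - [acid set free]) while solid is left; crystals form when [acid set free] > cs4 (cs4 = 22 mM, k4 = 2.58 /s)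
    electrophile + acid set free → side product (k5 = 0.583 /M/s)
    gas ⇌ free base, rate k6*(csat - [free base]) (k6 = 0.745 /s, csat = 28 mM)

- for acid set free the crystals are counted in
- as a solid, counted per litre of solution: crystals
- at the start none of free base is dissolved
- run time (theta): 20 s

- part of the electrophile that has reacted at the end, theta
- part of the electrophile that has reacted at the end, delta
- what raising the concentration of nucleophile from its lowest to its highest value here does to the part of the electrophile that has reacted (changes below 5 percentage points count as none) (it rises / it falls / no change)

I reckoned with two amounts, the nucleophile and the electrophile charged. In theta their ratio was 79.4 %. I called it the ceiling, the part of the electrophile that the nucleophile charged can couple one for one, with the nucleophile as limiting reagent. Time dropped out, because coupling at the charged concentrations had a half-life of 0.24 s against a run of 20 s.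

But the ceiling assumes free nucleophile, and the binding constant times the nucleophile charged was 34, so acid would bind it. I therefore put the first answer back in. Reaching the ceiling in theta set free 0.0500 M of acid, and the free base had to take it up. I reckoned the crossing of the gas at 20.9 mM/s with no free base dissolved, and at that rate the crossing would take 2.40 s, less than the run. With acid near its solubility of 22 mM, the side step would halve the electrophile in 54.0 s, longer than that crossing.

So the ceiling survived the second round, and I committed to 79.4 % for theta. In delta the ratio was 1.05, above unity, so I committed to 100 %. That made a rise of 21 percentage points, beyond the margin of 5 points.

The forecast gave 79.9 % for theta, a little above my ceiling, and 99.8 % for delta, with the trend it rises, holding that the “nucleophile is therefore the stoichiometric limit”. The simulation gave 79.5 % for theta and 99.8 % for delta, and the result for the trend was it rises, by 20 points.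

Theta ended close to its ceiling of 79.4 %, with 0 % of the nucleophile and 20.5 % of the electrophile left. Its coupling was half done by 0.403 s, while the side loss of electrophile had a half-life of 46 min at 1.87 s, long against the run. A further flask like theta, charged with 0.030 M of nucleophile, had a ceiling of 47.6 %, and it reached 47.7 %.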